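**Plan**

- Retrosynthesis: the free C3 lactol is traced to its (3R)-acetate, and the benzylic ester C–O bond (ring B CH2–O–acyl of ring A) is cut to give a ring A acid and a ring B/C alcohol. Ring C is then opened at O2–C3 to a 2-formylbenzoic acid, and the C3a–C3 and C7a–C1 bonds are cut together back to one aryne.
- Enabling feature: on ring B the lactone carbon C1 (on C7a) and the lactol carbon C3 (on C3a) sit on neighbouring ring carbons, with C7a beside the C7 oxygen and C3a beside the unsubstituted C4. This is the pattern a 3-alkoxyaryne acquires when a carbon nucleophile and then an electrophile add across it, and the C5/C7 oxygens around the C6 CH2O group make the bromide precursor mirror-symmetric.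
- Forward, ring B/C: aldehyde reduction and silylation, aryne coupling (vinyl as latent C3, CO2 as C1), ozonolysis with spontaneous closure of ring C, and BCl3 release of the C7 phenol.
- Forward, joining: acetylation of the lactol, desilylation, Mitsunobu coupling with the ring A acid (made in two steps), and removal of the acetate.
- Stereochemistry: C3 is the only stereocentre. It is set by lipase-catalysed dynamic kinetic acetylation of the racemic lactol, carried as the configurationally stable acetate, and uncovered with retention by lipase alcoholysis (acyl–oxygen cleavage).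

Key step: step 3

Numbering used in names: phthalide numbering with C1 the lactone carbonyl, O2, C3 the lactol carbon, then C3a, C4–C7, C7a. The target stereocentre is C3 and is (R).

Assumption: a 3-hydroxyphthalide can epimerise at C3 through its ring-opened formyl acid. It is assumed that this is slow in neutral, amine-free organic media, so the (3R) centre is stored as its acetate and released only in the last step.

**Step 1**
Reactants: 1 4-bromo-2,6-dimethoxybenzaldehyde
Product: 2 (4-bromo-2,6-dimethoxyphenyl)methanol
Conditions: NaBH4, MeOH/THF, 0 °C → rt; aq. NH4Cl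
Reagents that add atoms: none
Why: Sodium borohydride reduction of an aryl aldehyde is fast and leaves the aryl bromide and the methyl ethers untouched.

**Step 2**
Reactants: 2 (4-bromo-2,6-dimethoxyphenyl)methanol
Product: 3 5-bromo-1,3-dimethoxy-2-[(triisopropylsilyloxy)methyl]benzene
Conditions: TIPSCl, imidazole, DMF, rt
Reagents that add atoms: triisopropylsilyl chloride, CC(C)[Si](Cl)(C(C)C)C(C)C
Why: Imidazole-promoted silylation of a primary alcohol; the bulky triisopropylsilyl ether is chosen because it shields the benzylic oxygen from the amide base and Grignard reagent of step 3 and from BCl3 in step 5, yet is removed by fluoride.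

**Step 3**
Reactants: 3 5-bromo-1,3-dimethoxy-2-[(triisopropylsilyloxy)methyl]benzene; 4 vinylmagnesium bromide; 5 carbon dioxide
Product: 10 2,4-dimethoxy-3-[(triisopropylsilyloxy)methyl]-6-vinylbenzoic acid, via aryllithium 6 (not isolated), via aryne 7 (not isolated), via arylmagnesium bromide 8 (not isolated), via bromomagnesium carboxylate 9 (not isolated)
Conditions: lithium 2,2,6,6-tetramethylpiperidide (1.2 equiv), THF, −90 °C, 15 min; CH2=CHMgBr (3 equiv), −90 °C → rt; CO2 (gas), −40 °C → rt; 1 M HCl, 0 °C
Reagents that add atoms: none
Why: The amide base removes the ring hydrogen flanked by bromine and methoxy (either one, since 3 is mirror-symmetric) to give 6, which loses LiBr on warming to give aryne 7 across C3a–C7a. The vinyl Grignard reagent adds at C3a, the aryne carbon remote from the C7 methoxy group, because the electron-withdrawing oxygen polarises the triple bond and stabilises the carbanion developing at C7a, where magnesium is also held by the methoxy oxygen. The arylmagnesium 8 is then carboxylated by CO2 to 9 and protonated to 10, so C3a–C3 and C7a–C1 are formed in one flask. The closest known reaction type is the three-component aryne coupling (carbomagnesiation, then electrophilic trapping) of 3-alkoxyarynes generated from 3-haloanisoles. No ring is closed and no stereocentre is formed. The only selectivity needed is the regiochemistry of the addition, which is secured by methoxy on the C7 flank against hydrogen on the C4 flank, while the excess of Grignard reagent outcompetes addition of the hindered amide.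

**Step 4**
Reactants: 10 2,4-dimethoxy-3-[(triisopropylsilyloxy)methyl]-6-vinylbenzoic acid
Product: 13 racemic 3-hydroxy-5,7-dimethoxy-6-[(triisopropylsilyloxy)methyl]isobenzofuran-1(3H)-one, via ozonide 11 (not isolated), via formyl acid 12 (not isolated)
Conditions: O3, CH2Cl2, −78 °C; Me2S, −78 °C → rt
Reagents that add atoms: ozone, [O-][O+]=O
Why: Ozonolysis with reductive work-up cleaves the styrene much faster than the arene, and formyl acid 12 closes ring C spontaneously by 5-exo-trig addition of the carboxyl oxygen to the aldehyde (ring–chain tautomerism favouring the hydroxyphthalide), leaving C3 as a racemic, interconverting lactol centre.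

**Step 5**
Reactants: 13 racemic 3-hydroxy-5,7-dimethoxy-6-[(triisopropylsilyloxy)methyl]isobenzofuran-1(3H)-one
Product: 15 racemic 3,7-dihydroxy-5-methoxy-6-[(triisopropylsilyloxy)methyl]isobenzofuran-1(3H)-one, via bis(dichloroboryl) ether 14 (not isolated)
Conditions: BCl3 (2.5 equiv), CH2Cl2, −78 → 0 °C; then THF/H2O, 0 °C
Reagents that add atoms: none
Why: Chelation-controlled BCl3 O-demethylation: boron held on the lactone carbonyl reaches only the peri C7 methoxy group, so chloride removes that methyl, while the C5 methoxy (para to the carbonyl) and the hindered, weakly basic silyl ether on the boron-complexed, electron-poor ring should persist, and hydrolysis of 14 returns phenol and lactol.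

**Step 6**
Reactants: 15 racemic 3,7-dihydroxy-5-methoxy-6-[(triisopropylsilyloxy)methyl]isobenzofuran-1(3H)-one
Product: 16 (3R)-3-acetoxy-7-hydroxy-5-methoxy-6-[(triisopropylsilyloxy)methyl]isobenzofuran-1(3H)-one
Conditions: immobilised Burkholderia cepacia lipase, vinyl acetate (5 equiv), Et3N (5 mol%), toluene, 35 °C
Reagents that add atoms: vinyl acetate, C=COC(C)=O
Why: Lipase-catalysed dynamic kinetic resolution by irreversible acetylation, of the kind established for γ-hydroxybutenolide-type lactols: the lactol enantiomers interconvert through the ring-opened formyl acid while the enzyme acetylates one of them, its active site setting C3, and the empirical size rule for lipases (fused arene as the large substituent, ring oxygen as the medium one) predicts the (3R)-acetate, a sense to be confirmed on the acetate; the chelated, doubly flanked C7 phenol is not a substrate.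

**Step 7**
Reactants: 16 (3R)-3-acetoxy-7-hydroxy-5-methoxy-6-[(triisopropylsilyloxy)methyl]isobenzofuran-1(3H)-one
Product: 17 (3R)-3-acetoxy-7-hydroxy-6-(hydroxymethyl)-5-methoxyisobenzofuran-1(3H)-one
Conditions: HF·pyridine, pyridine, THF, 0 °C → rt
Reagents that add atoms: none
Why: Fluoride desilylation with buffered HF·pyridine, chosen over basic fluoride so that the base-labile acyl acetal and lactone survive and C3, now a non-ionising acyloxy acetal carbon, keeps its configuration.

**Step 8**
Reactants: 18 methyl 2,4-dihydroxy-3,6-dimethylbenzoate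
Product: 19 methyl 2-hydroxy-4-methoxy-3,6-dimethylbenzoate
Conditions: MeI (1.1 equiv), K2CO3, acetone, reflux
Reagents that add atoms: iodomethane, CI
Why: Williamson O-methylation is selective for the C4 hydroxyl because the C2 hydroxyl is locked in a hydrogen bond to the ester carbonyl and is far less nucleophilic.

**Step 9**
Reactants: 19 methyl 2-hydroxy-4-methoxy-3,6-dimethylbenzoate
Product: 20 2-hydroxy-4-methoxy-3,6-dimethylbenzoic acid
Conditions: KOH, DMSO/H2O, 90 °C; then 1 M HCl, 0 °C
Reagents that add atoms: potassium hydroxide, [K+].[OH-]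
Why: Saponification of the di-ortho-substituted ester needs hot hydroxide in aqueous DMSO, and cold acidification avoids decarboxylation of the electron-rich salicylic acid.

**Step 10**
Reactants: 17 (3R)-3-acetoxy-7-hydroxy-6-(hydroxymethyl)-5-methoxyisobenzofuran-1(3H)-one; 20 2-hydroxy-4-methoxy-3,6-dimethylbenzoic acid
Product: 21 [(3R)-3-acetoxy-7-hydroxy-5-methoxy-1-oxo-1,3-dihydroisobenzofuran-6-yl]methyl 2-hydroxy-4-methoxy-3,6-dimethylbenzoate
Conditions: PPh3, DIAD, THF, 0 °C → rt
Reagents that add atoms: none
Why: Mitsunobu esterification: acid 20 is by far the most acidic partner, so its carboxylate displaces the activated primary benzylic oxygen (no attack at the hindered acyl carbon is needed), the two chelated phenols being too weakly acidic to compete, as in known Mitsunobu esterifications of phenolic alcohols with phenolic acids, and the neutral conditions leave the C3 acetate centre untouched.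

**Step 11**
Reactants: 21 [(3R)-3-acetoxy-7-hydroxy-5-methoxy-1-oxo-1,3-dihydroisobenzofuran-6-yl]methyl 2-hydroxy-4-methoxy-3,6-dimethylbenzoate
Product: 22 [(3R)-3,7-dihydroxy-5-methoxy-1-oxo-1,3-dihydroisobenzofuran-6-yl]methyl 2-hydroxy-4-methoxy-3,6-dimethylbenzoate
Conditions: immobilised Burkholderia cepacia lipase, n-BuOH (5 equiv), t-BuOMe, 5–20 °C; filtration, evaporation below 25 °C
Reagents that add atoms: none
Why: Lipase-catalysed transesterification (alcoholysis) to n-butanol cleaves the acetyl–oxygen bond, so the C3–O bond is never broken and the (3R) configuration is retained; the enzyme that formed this acetate should accept it as its matched enantiomer, the hindered ring A ester and the lactone are not substrates, and the neutral, amine-free, cool medium keeps ring-opening of the liberated lactol slow.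

**Compound list**

1 | 4-bromo-2,6-dimethoxybenzaldehyde | COc1cc(Br)cc(OC)c1C=O | starting material
2 | (4-bromo-2,6-dimethoxyphenyl)methanol | COc1cc(Br)cc(OC)c1CO | intermediate
3 | 5-bromo-1,3-dimethoxy-2-[(triisopropylsilyloxy)methyl]benzene | COc1cc(Br)cc(OC)c1CO[Si](C(C)C)(C(C)C)C(C)C | intermediate
4 | vinylmagnesium bromide | C=C[Mg]Br | starting material
5 | carbon dioxide | O=C=O | starting material
6 | {6-bromo-2,4-dimethoxy-3-[(triisopropylsilyloxy)methyl]phenyl}lithium (in flask) | COc1cc(Br)c([Li])c(OC)c1CO[Si](C(C)C)(C(C)C)C(C)C | intermediate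
7 | 3,5-dimethoxy-4-[(triisopropylsilyloxy)methyl]-1,2-didehydrobenzene, the C3a–C7a aryne (in flask) | COC1=CC#CC(OC)=C1CO[Si](C(C)C)(C(C)C)C(C)C | intermediate
8 | {2,4-dimethoxy-3-[(triisopropylsilyloxy)methyl]-6-vinylphenyl}magnesium bromide (in flask) | C=Cc1cc(OC)c(CO[Si](C(C)C)(C(C)C)C(C)C)c(OC)c1[Mg]Br | intermediate
9 | bromomagnesium 2,4-dimethoxy-3-[(triisopropylsilyloxy)methyl]-6-vinylbenzoate (in flask) | C=Cc1cc(OC)c(CO[Si](C(C)C)(C(C)C)C(C)C)c(OC)c1C(=O)O[Mg]Br | intermediate
10 | 2,4-dimethoxy-3-[(triisopropylsilyloxy)methyl]-6-vinylbenzoic acid | C=Cc1cc(OC)c(CO[Si](C(C)C)(C(C)C)C(C)C)c(OC)c1C(=O)O | intermediate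
11 | 2,4-dimethoxy-6-(1,2,4-trioxolan-3-yl)-3-[(triisopropylsilyloxy)methyl]benzoic acid (in flask) | OC(=O)c1c(OC)c(CO[Si](C(C)C)(C(C)C)C(C)C)c(OC)cc1C2OCOO2 | intermediate
12 | 6-formyl-2,4-dimethoxy-3-[(triisopropylsilyloxy)methyl]benzoic acid (in flask) | O=Cc1cc(OC)c(CO[Si](C(C)C)(C(C)C)C(C)C)c(OC)c1C(=O)O | intermediate
13 | racemic 3-hydroxy-5,7-dimethoxy-6-[(triisopropylsilyloxy)methyl]isobenzofuran-1(3H)-one | COc1cc2c(c(OC)c1CO[Si](C(C)C)(C(C)C)C(C)C)C(=O)OC2O | intermediate
14 | 3,7-bis(dichloroboryloxy)-5-methoxy-6-[(triisopropylsilyloxy)methyl]isobenzofuran-1(3H)-one (in flask) | COc1cc2c(c(OB(Cl)Cl)c1CO[Si](C(C)C)(C(C)C)C(C)C)C(=O)OC2OB(Cl)Cl | intermediate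
15 | racemic 3,7-dihydroxy-5-methoxy-6-[(triisopropylsilyloxy)methyl]isobenzofuran-1(3H)-one | COc1cc2c(c(O)c1CO[Si](C(C)C)(C(C)C)C(C)C)C(=O)OC2O | intermediate
16 | (3R)-3-acetoxy-7-hydroxy-5-methoxy-6-[(triisopropylsilyloxy)methyl]isobenzofuran-1(3H)-one | COc1cc2c(c(O)c1CO[Si](C(C)C)(C(C)C)C(C)C)C(=O)O[C@H]2OC(C)=O | intermediate
17 | (3R)-3-acetoxy-7-hydroxy-6-(hydroxymethyl)-5-methoxyisobenzofuran-1(3H)-one | COc1cc2c(c(O)c1CO)C(=O)O[C@H]2OC(C)=O | intermediate
18 | methyl 2,4-dihydroxy-3,6-dimethylbenzoate | COC(=O)c1c(C)cc(O)c(C)c1O | starting material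
19 | methyl 2-hydroxy-4-methoxy-3,6-dimethylbenzoate | COC(=O)c1c(C)cc(OC)c(C)c1O | intermediate
20 | 2-hydroxy-4-methoxy-3,6-dimethylbenzoic acid | COc1cc(C)c(C(=O)O)c(O)c1C | intermediate
21 | [(3R)-3-acetoxy-7-hydroxy-5-methoxy-1-oxo-1,3-dihydroisobenzofuran-6-yl]methyl 2-hydroxy-4-methoxy-3,6-dimethylbenzoate | COc1cc(C)c(C(=O)OCc2c(OC)cc3c(c2O)C(=O)O[C@H]3OC(C)=O)c(O)c1C | intermediate
22 | [(3R)-3,7-dihydroxy-5-methoxy-1-oxo-1,3-dihydroisobenzofuran-6-yl]methyl 2-hydroxy-4-methoxy-3,6-dimethylbenzoate (CNP0398000.1) | COc1cc(C)c(C(=O)OCc2c(OC)cc3c(c2O)C(=O)O[C@H]3O)c(O)c1C | target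

**Step count**

Total: 11 steps. Longest linear sequence: 9 steps (steps 1–7, 10 and 11); steps 8 and 9 form the ring A branch.

**Steps most likely to fail**

Risk 1, step 3. The lithiated bromide may collapse to the aryne before enough vinyl nucleophile is at hand, so that the amide base, the liberated amine or already formed arylmagnesium species add to the aryne in place of the vinyl group. Carboxylation of the doubly flanked arylmagnesium may also stay incomplete. The fallback makes the two carbon–carbon bonds one after the other by lithiation chemistry, without an aryne. Setting out from 3, bromine–lithium exchange (n-BuLi, THF, −78 °C) and quenching with DMF should give 3,5-dimethoxy-4-[(triisopropylsilyloxy)methyl]benzaldehyde F1. Addition of lithium N,N,N'-trimethylethylenediamide masks the aldehyde in the flask as lithium α-amino alkoxide F2. n-BuLi then removes the ring hydrogen flanked by this directing group and a methoxy group (directed ortho-metalation) to give aryllithium F3. CO2 and a mildly acidic work-up should release formyl acid 12, which closes to lactol 13. The route is rejoined at 13, with steps 3 and 4 replaced.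

Risk 2, step 5. The silyl group may be lost, or the benzylic carbon–oxygen bond may ionise, assisted by the boron phenoxide that forms on the neighbouring C7 oxygen. The C5 methoxy group may also react if the mixture has to be warmed to drive the lactone-directed cleavage. The fallback postpones the demethylation until the silicon is gone and the ester is in place, with the lactol masked as a methyl acetal. Setting out from 13, MeOH, HC(OMe)3 and pyridinium p-toluenesulfonate should give 3,5,7-trimethoxy-6-[(triisopropylsilyloxy)methyl]isobenzofuran-1(3H)-one F4. Bu4NF in THF then frees 6-(hydroxymethyl)-3,5,7-trimethoxyisobenzofuran-1(3H)-one F5. Mitsunobu esterification with acid 20 (PPh3, DIAD) gives (3,5,7-trimethoxy-1-oxo-1,3-dihydroisobenzofuran-6-yl)methyl 2-hydroxy-4-methoxy-3,6-dimethylbenzoate F6. BCl3 in CH2Cl2 followed by aqueous THF removes the C7 methyl group and the acetal methyl group to give the racemic form of the target, (3,7-dihydroxy-5-methoxy-1-oxo-1,3-dihydroisobenzofuran-6-yl)methyl 2-hydroxy-4-methoxy-3,6-dimethylbenzoate F7. Lipase-catalysed dynamic acetylation of F7 under the conditions of step 6 then leads to acetate 21, where the route is rejoined before step 11 (steps 5, 6, 7 and 10 replaced).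

Risk 3, step 6. The enzyme may discriminate poorly between the lactol enantiomers, or in the opposite sense, with this hindered fused lactol. Racemisation may also be slow relative to acetylation, so that the process stalls as a simple kinetic resolution. The fallback uses chemical in place of enzymatic asymmetric acyl transfer. Setting out from 15, acylative dynamic kinetic resolution with acetic anhydride, i-Pr2NEt and a chiral isothiourea acyl-transfer catalyst of the benzotetramisole type should give acetate 16 directly, where the route is rejoined. Both antipodes of the catalyst are available, so the sense can be chosen. No compound outside the list arises (F0).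

**Further compounds**

F1 | step 3 | 3,5-dimethoxy-4-[(triisopropylsilyloxy)methyl]benzaldehyde | COc1cc(C=O)cc(OC)c1CO[Si](C(C)C)(C(C)C)C(C)C
F2 | step 3 | lithium {[2-(dimethylamino)ethyl](methyl)amino}{3,5-dimethoxy-4-[(triisopropylsilyloxy)methyl]phenyl}methanolate (lithium α-amino alkoxide, in flask) | COc1cc(C(O[Li])N(C)CCN(C)C)cc(OC)c1CO[Si](C(C)C)(C(C)C)C(C)C
F3 | step 3 | 2-lithio derivative of F2 (aryllithium, in flask) | COc1cc(C(O[Li])N(C)CCN(C)C)c([Li])c(OC)c1CO[Si](C(C)C)(C(C)C)C(C)C
F4 | step 5 | racemic 3,5,7-trimethoxy-6-[(triisopropylsilyloxy)methyl]isobenzofuran-1(3H)-one | COc1cc2c(c(OC)c1CO[Si](C(C)C)(C(C)C)C(C)C)C(=O)OC2OC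
F5 | step 5 | racemic 6-(hydroxymethyl)-3,5,7-trimethoxyisobenzofuran-1(3H)-one | COc1cc2c(c(OC)c1CO)C(=O)OC2OC
F6 | step 5 | racemic (3,5,7-trimethoxy-1-oxo-1,3-dihydroisobenzofuran-6-yl)methyl 2-hydroxy-4-methoxy-3,6-dimethylbenzoate | COc1cc(C)c(C(=O)OCc2c(OC)cc3c(c2OC)C(=O)OC3OC)c(O)c1C
F7 | step 5 | racemic (3,7-dihydroxy-5-methoxy-1-oxo-1,3-dihydroisobenzofuran-6-yl)methyl 2-hydroxy-4-methoxy-3,6-dimethylbenzoate | COc1cc(C)c(C(=O)OCc2c(OC)cc3c(c2O)C(=O)OC3O)c(O)c1C
F0 | step 6 | none | none
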